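**Retrosynthetic overview**

1. Target 22 comes from flavone 21 by one BCl3 cleavage of the two benzyl ethers and the tert-butyl ether, and 21 from 2'-phenol 20 by O-methylation.
2. The strategy rests on ring B: its oxygens at C2' and C5' are para to each other, C1' (bonded to chromone C2) is ortho to the C2' oxygen, and the C4' oxygen sits next to C5'. This maps onto a benzannulation in which the carbene carbon becomes C5'(OMe), the vinyl ether carbons C4'(O-t-Bu) and C3', a CO ligand C2'(OH), and the terminal alkyne C1' and C6'.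
3. The partners are 2-ethynylchromone 13 and chromium carbene 18 (from tert-butyl vinyl ether, Cr(CO)6 and Me3OBF4).
4. Alkyne 13 comes from 3-methoxychromone 8 by C2 zincation/iodination, Sonogashira coupling and desilylation; ring C of 8 is closed from ortho-hydroxy ω-methoxyacetophenone 6 with DMF dimethyl acetal.
5. Ring A is bought as symmetric 1,3,5-tris(benzyloxy)benzene and elaborated by dibromination, Cu methoxylation, acylation and mono-debenzylation. Order of rings: A (purchased), C (step 5), B (step 10).

Key step: step 10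

Remark on the chemistry: 1,3,5-tris(benzyloxy)benzene is taken as a purchasable compound and replaces syringol as the ring-A source, because its symmetry makes every ring-A step regiochemically unambiguous.

**Route**

Step 1
Reactants: 1 1,3,5-tris(benzyloxy)benzene
Product: 2 1,3,5-tris(benzyloxy)-2,4-dibromobenzene
Conditions: NBS (2.05 equiv), CH2Cl2, −20 °C to rt, dark
Reagents that add atoms: N-bromosuccinimide, O=C1CCC(=O)N1Br
Why: Electrophilic aromatic bromination of the phloroglucinol triether should stop at the 2,4-dibromide, because the three ring positions are equivalent at the start and each bromine lowers the reactivity of those that remain.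

Step 2
Reactants: 2 1,3,5-tris(benzyloxy)-2,4-dibromobenzene
Product: 3 1,3,5-tris(benzyloxy)-2,4-dimethoxybenzene
Conditions: NaOMe (MeOH solution, excess), CuBr, DMF, 110 °C, Ar
Reagents that add atoms: sodium methoxide (NaOMe), [Na+].[O-]C
Why: Ullmann-type copper-mediated methoxylation of aryl bromides is established for electron-rich bromides flanked by alkoxy groups, and benzyl ethers are inert to methoxide.

Step 3
Reactants: 3 1,3,5-tris(benzyloxy)-2,4-dimethoxybenzene; 4 methoxyacetic acid
Product: 5 2-methoxy-1-[2,4,6-tris(benzyloxy)-3,5-dimethoxyphenyl]ethan-1-one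
Conditions: (CF3CO)2O, CH2Cl2, 0 °C to rt
Reagents that add atoms: methoxyacetic acid (4), COCC(=O)O
Why: Friedel–Crafts acylation through the mixed trifluoroacetic anhydride of 4 needs no metal Lewis acid, so the benzyl ethers should survive, and the single free ring carbon is activated by two ortho oxygens and one para oxygen.

Step 4
Reactants: 5 2-methoxy-1-[2,4,6-tris(benzyloxy)-3,5-dimethoxyphenyl]ethan-1-one
Product: 6 1-[2,4-bis(benzyloxy)-6-hydroxy-3,5-dimethoxyphenyl]-2-methoxyethan-1-one
Conditions: MgBr2·OEt2 (1.5 equiv), toluene–Et2O, 60 °C; 1 M HCl work-up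
Reagents that add atoms: none
Why: Chelation-controlled ether cleavage, in which MgBr2 held between the ketone oxygen and an ortho benzyloxy oxygen delivers bromide to that benzyl group only; the two ortho ethers are equivalent by symmetry and the magnesium phenoxide chelate formed first should block a second cleavage.

Step 5
Reactants: 6 1-[2,4-bis(benzyloxy)-6-hydroxy-3,5-dimethoxyphenyl]-2-methoxyethan-1-one
Product: 8 5,7-bis(benzyloxy)-3,6,8-trimethoxy-4H-chromen-4-one, via enaminone 7 (not isolated)
Conditions: Me2NCH(OMe)2 (3 equiv), toluene, 95 °C; then AcOH, 60 °C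
Reagents that add atoms: N,N-dimethylformamide dimethyl acetal, COC(OC)N(C)C
Why: Enaminone route to chromones, in which the methylene between the ketone and the methoxy group condenses with the amide acetal and the ortho phenol then adds to the enaminone carbon and expels dimethylamine (addition–elimination), closing ring C with C2 unsubstituted.

Step 6
Reactants: 8 5,7-bis(benzyloxy)-3,6,8-trimethoxy-4H-chromen-4-one
Product: 10 5,7-bis(benzyloxy)-2-iodo-3,6,8-trimethoxy-4H-chromen-4-one, via 2-chromonylzinc chloride 9 (not isolated)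
Conditions: TMPZnCl·LiCl (TMP = 2,2,6,6-tetramethylpiperidin-1-yl), THF, 0 °C to rt; then I2, THF, 0 °C
Reagents that add atoms: iodine, II
Why: Directed zincation with the hindered zinc amide should remove the only acidic sp2 hydrogen (C2–H, flanked by the ring oxygen and the 3-methoxy group) without the ring opening open to a 2-lithiochromone, and iodinolysis of the C–Zn bond gives the 2-iodide.

Step 7
Reactants: 10 5,7-bis(benzyloxy)-2-iodo-3,6,8-trimethoxy-4H-chromen-4-one; 11 trimethylsilylacetylene
Product: 12 5,7-bis(benzyloxy)-3,6,8-trimethoxy-2-[(trimethylsilyl)ethynyl]-4H-chromen-4-one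
Conditions: PdCl2(PPh3)2 (cat.), CuI (cat.), Et3N, THF, rt, Ar
Reagents that add atoms: trimethylsilylacetylene (11), C#C[Si](C)(C)C
Why: Sonogashira coupling, in which the 2-iodochromone behaves as a vinylogous acyl iodide that adds readily to zerovalent palladium, while the tertiary amine base cannot displace iodide by addition–elimination.

Step 8
Reactants: 12 5,7-bis(benzyloxy)-3,6,8-trimethoxy-2-[(trimethylsilyl)ethynyl]-4H-chromen-4-one
Product: 13 5,7-bis(benzyloxy)-2-ethynyl-3,6,8-trimethoxy-4H-chromen-4-one
Conditions: Bu4NF, AcOH, THF, −20 to 0 °C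
Reagents that add atoms: none
Why: Fluoride-induced protodesilylation of the alkynylsilane, buffered with acetic acid so that no alkoxide or basic fluoride adds to the electrophilic 2-alkynylchromone.

Step 9
Reactants: 14 tert-butyl vinyl ether; 15 chromium hexacarbonyl Cr(CO)6
Product: 18 pentacarbonyl[methoxy(1-tert-butoxyvinyl)carbene]chromium, via 1-tert-butoxyvinyllithium 16 (not isolated), via lithium acylpentacarbonylchromate 17 (not isolated)
Conditions: t-BuLi, THF–pentane, −78 to 0 °C; Cr(CO)6, THF, 0 °C to rt; evaporate; Me3OBF4, CH2Cl2, 0 °C; SiO2 filtration under Ar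
Reagents that add atoms: trimethyloxonium tetrafluoroborate, C[O+](C)C.F[B-](F)(F)F
Why: Fischer carbene synthesis, comprising α-lithiation of the vinyl ether, addition of the vinyllithium to a CO ligand of Cr(CO)6 and O-methylation of the acylchromate, as practised for the closely related complexes made from 2-lithiodihydropyran.

Step 10
Reactants: 13 5,7-bis(benzyloxy)-2-ethynyl-3,6,8-trimethoxy-4H-chromen-4-one; 18 pentacarbonyl[methoxy(1-tert-butoxyvinyl)carbene]chromium
Product: 20 5,7-bis(benzyloxy)-2-(4-tert-butoxy-2-hydroxy-5-methoxyphenyl)-3,6,8-trimethoxy-4H-chromen-4-one, via tricarbonylchromium arene complex 19 (not isolated)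
Conditions: 18 (1.5 equiv), THF (0.05 M), 50 °C, Ar; then air, daylight, EtOAc, rt
Reagents that add atoms: none
Why: This is a Dötz benzannulation of an alkenyl(alkoxy)carbene complex of zerovalent chromium with a terminal alkyne, a well-established reaction type whose closest relatives are the cyclic 1-alkoxyalkenyl complexes derived from dihydropyran and furan. Thermal loss of one CO from 18 opens a site for alkyne 13, which inserts into the Cr=C bond so that its CH terminus bonds to the former carbene carbon (C5'–C6'), and migratory CO insertion into the new chromium vinylcarbene gives an η4-vinylketene (C1'–C2'). Ring B is then closed by a six-electron electrocyclization of this dienylketene onto the CH2 terminus of the vinyl ether (C2'–C3'), and enolization of the cyclohexadienone gives the phenol as its Cr(CO)3 complex 19, which mild aerobic demetalation in daylight should convert to 20. No stereocenter is formed. The step needs the alkyne to insert with its chromonyl-bearing carbon on the chromium side (and so next to the CO-derived C2'), which is the normal outcome for terminal alkynes because the larger substituent stays away from the carbene substituents, and here the size difference between H and the 3-methoxychromon-2-yl group is large. It also needs phenol formation to outrun cyclobutenone, indene and two-alkyne pathways, which chromium, an alkenyl carbene, THF near 50 °C and moderate dilution favour, and it needs a non-oxidizing work-up (air, not (NH4)2Ce(NO3)6) so that the para-methoxyphenol is not carried on to the quinone.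

Step 11
Reactants: 20 5,7-bis(benzyloxy)-2-(4-tert-butoxy-2-hydroxy-5-methoxyphenyl)-3,6,8-trimethoxy-4H-chromen-4-one
Product: 21 5,7-bis(benzyloxy)-2-(4-tert-butoxy-2,5-dimethoxyphenyl)-3,6,8-trimethoxy-4H-chromen-4-one
Conditions: MeI, K2CO3, DMF, rt
Reagents that add atoms: iodomethane, CI
Why: Williamson O-methylation of the only free phenol; the tert-butyl ether, the benzyl ethers and the chromone are stable to K2CO3 in DMF at room temperature.

Step 12
Reactants: 21 5,7-bis(benzyloxy)-2-(4-tert-butoxy-2,5-dimethoxyphenyl)-3,6,8-trimethoxy-4H-chromen-4-one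
Product: 22 5,7-dihydroxy-2-(4-hydroxy-2,5-dimethoxyphenyl)-3,6,8-trimethoxy-4H-chromen-4-one (5,7,4'-trihydroxy-3,6,8,2',5'-pentamethoxyflavone)
Conditions: BCl3 (CH2Cl2 solution, excess), C6HMe5, CH2Cl2, −78 to −20 °C; H2O work-up
Reagents that add atoms: none
Why: Lewis acid ether cleavage, in which BCl3 ionizes the benzyl and tert-butyl ethers (stabilized carbocations) at −78 °C, well below the temperature at which it attacks aryl methyl ethers, while pentamethylbenzene traps the benzyl cations so that ring B is not C-alkylated.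

**Compound list**

1 | 1,3,5-tris(benzyloxy)benzene | c1ccc(COc2cc(OCc3ccccc3)cc(OCc3ccccc3)c2)cc1 | starting material
2 | 1,3,5-tris(benzyloxy)-2,4-dibromobenzene | Brc1c(OCc2ccccc2)cc(OCc2ccccc2)c(Br)c1OCc1ccccc1 | intermediate
3 | 1,3,5-tris(benzyloxy)-2,4-dimethoxybenzene | COc1c(OCc2ccccc2)cc(OCc2ccccc2)c(OC)c1OCc1ccccc1 | intermediate
4 | methoxyacetic acid | COCC(=O)O | starting material
5 | 2-methoxy-1-[2,4,6-tris(benzyloxy)-3,5-dimethoxyphenyl]ethan-1-one | COCC(=O)c1c(OCc2ccccc2)c(OC)c(OCc2ccccc2)c(OC)c1OCc1ccccc1 | intermediate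
6 | 1-[2,4-bis(benzyloxy)-6-hydroxy-3,5-dimethoxyphenyl]-2-methoxyethan-1-one | COCC(=O)c1c(O)c(OC)c(OCc2ccccc2)c(OC)c1OCc1ccccc1 | intermediate
7 | 1-[2,4-bis(benzyloxy)-6-hydroxy-3,5-dimethoxyphenyl]-3-(dimethylamino)-2-methoxyprop-2-en-1-one (enaminone; alkene geometry not controlled and without consequence) | COC(=CN(C)C)C(=O)c1c(O)c(OC)c(OCc2ccccc2)c(OC)c1OCc1ccccc1 | intermediate
8 | 5,7-bis(benzyloxy)-3,6,8-trimethoxy-4H-chromen-4-one | COc1coc2c(OC)c(OCc3ccccc3)c(OC)c(OCc3ccccc3)c2c1=O | intermediate
9 | [5,7-bis(benzyloxy)-3,6,8-trimethoxy-4-oxo-4H-chromen-2-yl]zinc chloride (as its LiCl adduct) | COc1c([Zn]Cl)oc2c(OC)c(OCc3ccccc3)c(OC)c(OCc3ccccc3)c2c1=O | intermediate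
10 | 5,7-bis(benzyloxy)-2-iodo-3,6,8-trimethoxy-4H-chromen-4-one | COc1c(I)oc2c(OC)c(OCc3ccccc3)c(OC)c(OCc3ccccc3)c2c1=O | intermediate
11 | trimethylsilylacetylene | C#C[Si](C)(C)C | starting material
12 | 5,7-bis(benzyloxy)-3,6,8-trimethoxy-2-[(trimethylsilyl)ethynyl]-4H-chromen-4-one | COc1c(C#C[Si](C)(C)C)oc2c(OC)c(OCc3ccccc3)c(OC)c(OCc3ccccc3)c2c1=O | intermediate
13 | 5,7-bis(benzyloxy)-2-ethynyl-3,6,8-trimethoxy-4H-chromen-4-one | C#Cc1oc2c(OC)c(OCc3ccccc3)c(OC)c(OCc3ccccc3)c2c(=O)c1OC | intermediate
14 | tert-butyl vinyl ether | C=COC(C)(C)C | starting material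
15 | chromium hexacarbonyl Cr(CO)6 | O=C=[Cr](=C=O)(=C=O)(=C=O)(=C=O)=C=O | starting material
16 | 1-tert-butoxyvinyllithium | [Li]C(=C)OC(C)(C)C | intermediate
17 | lithium acylpentacarbonylchromate Li[(CO)5Cr=C(O)C(O-t-Bu)=CH2] | [Li+].[O-]C(C(=C)OC(C)(C)C)=[Cr](=C=O)(=C=O)(=C=O)(=C=O)=C=O | intermediate
18 | pentacarbonyl[methoxy(1-tert-butoxyvinyl)carbene]chromium | COC(C(=C)OC(C)(C)C)=[Cr](=C=O)(=C=O)(=C=O)(=C=O)=C=O | intermediate
19 | tricarbonylchromium complex of 20, Cr(CO)3 bound η6 to ring B (written as its two components; the η6 bond is not drawn) | COc1cc(-c2oc3c(OC)c(OCc4ccccc4)c(OC)c(OCc4ccccc4)c3c(=O)c2OC)c(O)cc1OC(C)(C)C.O=C=[Cr](=C=O)=C=O | intermediate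
20 | 5,7-bis(benzyloxy)-2-(4-tert-butoxy-2-hydroxy-5-methoxyphenyl)-3,6,8-trimethoxy-4H-chromen-4-one | COc1cc(-c2oc3c(OC)c(OCc4ccccc4)c(OC)c(OCc4ccccc4)c3c(=O)c2OC)c(O)cc1OC(C)(C)C | intermediate
21 | 5,7-bis(benzyloxy)-2-(4-tert-butoxy-2,5-dimethoxyphenyl)-3,6,8-trimethoxy-4H-chromen-4-one | COc1cc(-c2oc3c(OC)c(OCc4ccccc4)c(OC)c(OCc4ccccc4)c3c(=O)c2OC)c(OC)cc1OC(C)(C)C | intermediate
22 | 5,7,4'-trihydroxy-3,6,8,2',5'-pentamethoxyflavone | COc1cc(-c2oc3c(OC)c(O)c(OC)c(O)c3c(=O)c2OC)c(OC)cc1O | target

**Step count**

Total: 12 steps. Longest linear sequence: 11 steps (steps 1–8, then 10–12, from compound 1); the carbene branch is one step (step 9).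

**Steps most likely to fail**

Step 10 (benzannulation). The conjugated, electron-poor alkyne may insert slowly, and coordination of the chromone carbonyl or the 3-methoxy oxygen to chromium in the vinylcarbene could divert the sequence to cyclobutenone, indene or two-alkyne products. The electron-rich para-methoxyphenol could also be over-oxidized during demetalation. The fallback builds the C2–C1' bond instead of ring B; it sets out from chromone 8 through its zinc reagent 9 and returns to the route at target 22. Negishi coupling of 9 with an excess of commercial 1,4-dibromo-2,5-dimethoxybenzene (Pd(OAc)2, SPhos, THF, 50 °C) should give 5,7-bis(benzyloxy)-2-(4-bromo-2,5-dimethoxyphenyl)-3,6,8-trimethoxy-4H-chromen-4-one F1. Miyaura borylation (B2pin2, PdCl2(dppf), KOAc, dioxane, 90 °C) should give 5,7-bis(benzyloxy)-2-[2,5-dimethoxy-4-(4,4,5,5-tetramethyl-1,3,2-dioxaborolan-2-yl)phenyl]-3,6,8-trimethoxy-4H-chromen-4-one F2. Oxidation with NaBO3·4H2O in THF–water should give 5,7-bis(benzyloxy)-2-(4-hydroxy-2,5-dimethoxyphenyl)-3,6,8-trimethoxy-4H-chromen-4-one F3, and hydrogenolysis (H2, Pd/C, EtOAc–MeOH) then removes both benzyl groups to give 22.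

Step 9 (carbene synthesis). Deprotonation of the hindered vinyl ether by t-BuLi may be incomplete or may lose out to attack of the base on THF, and the acylchromate may decompose before O-methylation. The fallback is a tin relay that sets out from 14 and returns at vinyllithium 16. Metalation of 14 with the n-BuLi/KO-t-Bu superbase (THF, −78 °C), for which oxygen coordination matters less, should give 1-tert-butoxyvinylpotassium F4. Quenching with Bu3SnCl should give distillable tributyl(1-tert-butoxyvinyl)stannane F5. Tin–lithium exchange of the purified stannane (n-BuLi, THF, −78 °C) then delivers 16 free of excess base for addition to Cr(CO)6 as in step 9.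

Step 2 (double methoxylation). The bromines, each flanked by two benzyloxy groups, may undergo reductive loss of bromine or stall after the first substitution. The fallback separates C–O bond formation from methylation; it sets out from dibromide 2 and returns at 3. Palladium-catalysed hydroxylation (Pd2(dba)3, tBuXPhos, KOH, dioxane–water, 100 °C) should give 2,4,6-tris(benzyloxy)benzene-1,3-diol F6, which is methylated with MeI and K2CO3 in acetone to give 3.

**Further compounds**

F1 | step 10 | 5,7-bis(benzyloxy)-2-(4-bromo-2,5-dimethoxyphenyl)-3,6,8-trimethoxy-4H-chromen-4-one | COc1cc(-c2oc3c(OC)c(OCc4ccccc4)c(OC)c(OCc4ccccc4)c3c(=O)c2OC)c(OC)cc1Br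
F2 | step 10 | 5,7-bis(benzyloxy)-2-[2,5-dimethoxy-4-(4,4,5,5-tetramethyl-1,3,2-dioxaborolan-2-yl)phenyl]-3,6,8-trimethoxy-4H-chromen-4-one | COc1cc(-c2oc3c(OC)c(OCc4ccccc4)c(OC)c(OCc4ccccc4)c3c(=O)c2OC)c(OC)cc1B1OC(C)(C)C(C)(C)O1
F3 | step 10 | 5,7-bis(benzyloxy)-2-(4-hydroxy-2,5-dimethoxyphenyl)-3,6,8-trimethoxy-4H-chromen-4-one | COc1cc(-c2oc3c(OC)c(OCc4ccccc4)c(OC)c(OCc4ccccc4)c3c(=O)c2OC)c(OC)cc1O
F4 | step 9 | 1-tert-butoxyvinylpotassium | [K]C(=C)OC(C)(C)C
F5 | step 9 | tributyl(1-tert-butoxyvinyl)stannane | CCCC[Sn](CCCC)(CCCC)C(=C)OC(C)(C)C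
F6 | step 2 | 2,4,6-tris(benzyloxy)benzene-1,3-diol | Oc1c(OCc2ccccc2)cc(OCc2ccccc2)c(O)c1OCc1ccccc1
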